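At 20 min the flask, closed and held at constant temperature, had to show how target and isomer of the product A stood against each other, but the larch and birch runs ended at 12.0 min.

| flask | substrate | reagent | remark | time |
|---|---|---|---|---|
| larch | 0.050 M | 0.037 M | run made earlier |  |
| birch | 0.050 M | 0.056 M | run made earlier |  |
| flask | 0.050 M | 0.0750 M |  | 20 min |

| run | time / min | target / % | isomer of the product A / % |
|---|---|---|---|
| larch | 0.833 | 22 | 6 |
| larch | 2.50 | 17 | 7 |
| larch | 4.00 | 14 | 7 |
| larch | 6.00 | 16 | 12 |
| larch | 10.0 | 13 | 8 |
| larch | 12.0 | 5 | 12 |
| birch | 2.00 | 28 | 8 |
| birch | 4.00 | 22 | 7 |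
| birch | 6.00 | 19 | 10 |
| birch | 8.00 | 16 | 8 |
| birch | 10.0 | 15 | 12 |
| birch | 12.0 | 8 | 10 |

(scatter of a reading: 2 percentage points)

- share of target in target plus isomer of the product A at 2.5 s
- share of target in target plus isomer of the product A at 20 min
- which of target and isomer of the product A there is more of at 20 min

I replaced the ends of the curves by their mean, the late share: target summed over the last two readings of both runs, divided by target plus isomer of the product A summed over the same readings, 49.4%. The larch run by itself gave 47.4% and the birch run 51.1%, with a scatter of 2 percentage points on each reading, so I let them stand as one value for the flask. But a mean hides a slope: the last readings by themselves gave 37.1%. So I committed to a share between these two at 20 min, with the isomer of the product A ahead at either end .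

The forecast gave 82% at 2.5 s, 32% at 20 min and the lead to the isomer of the product A, on the ground that “The target appears quickly and then falls steadily”.

The flask gave 92.9% and 44.9%, with 12.8% target against 15.8% isomer of the product A, so the lead went to the isomer of the product A.

    substrate + reagent ⇌ isomer of the product A (K = 230 L mol⁻¹, k = 0.0210 L mol⁻¹ s⁻¹)
    target ⇌ isomer of the product B (K = 4.60, k = 0.00810 s⁻¹)
    substrate + reagent ⇌ target (K = 39.0 L mol⁻¹, k = 0.280 L mol⁻¹ s⁻¹)

The flask's share at 20 min lay 4.5 points below the late share and above the last readings ; from 10.0 min to 20.0 min the flask's target went from 14.3% to 12.8%, while its isomer of the product A rose from 12.4% to 15.8%. The neighbour flask charged with 0.13 M of reagent got the same reckoning, a share between 37.1% and 49.4%. At 20 min it held 13.6% target and 17.2% isomer of the product A, a share of 44.3%.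

The earlier runs and the new flask come from a simulation from invented constants, noise included.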